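Compound numbers are fixed by the steps below (1–39; 39 is the target) and are used in every section.

## Analysis of the target

Target 39 is a cycloheptane (ring atoms C1, C5, C6, C7, C8, C9, C10) cis-fused through C6–C7 to an α-methylene γ-lactone (C11, carbonyl C12, exocyclic C13, ring oxygen on C6). C1 is a quaternary carbinol carrying the 3-hydroxybutanoyl chain (ketone C2, C3, carbinol C4); C10 carries a methyl group, C9 a free hydroxyl and the C5 oxygen a (2R)-2-methylbutanoate. The descriptors are 1S, 4S, 5S, 6R, 7S, 9R, 10S. Calling α the ring face that holds C11 at C7, the lactone oxygen on C6, the C1 hydroxyl and the C10 methyl are α, whereas the C5 acyloxy group, the C9 hydroxyl and the C2 acyl branch on C1 are β. C5–O is therefore trans to both oxygen neighbours, the C10 methyl is cis to the C1 hydroxyl and trans to the C9 hydroxyl, and C4 is insulated from the ring by the ketone and needs its own control. The sensitive functions are the methylene lactone (a Michael acceptor), the β-hydroxy ketone (dehydration, retro-aldol), the tertiary ketol at C1, an ester with an epimerisable α-centre, and four hydroxyls of which only the most hindered (C5) is acylated. The hard point is C1: a fully substituted carbon that is a carbinol, the anchor of the acyl chain and the neighbour of C5 and C10, set in a seven-membered ring for which few direct ring-forming reactions exist. The strategy rests on the array C5–C1–C10–C9: C1 bears the carbonyl carbon C2, the adjacent C10 bears a methyl group, and both are flanked by the oxygenated C5 and C9. This is a but-2-ynoate (C2–C1≡C10–CH3) inserted into the C5–C9 bond of a cyclopentanone (C5, C6, C7, C8, C9) that already carries the acetic acid arm C11–C12 on C7.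

## Retrosynthetic reasoning

39 to 38. The last operation only releases the C9 and C1 hydroxyls from their silyl ethers. With the β-hydroxy ketone, the ketol and the methylene lactone all present, nothing harsher than a buffered fluoride source is acceptable at the end.

38 to 34 and 35 (C3–C4). The chain is cut at the aldol bond, giving methyl ketone 34 and acetaldehyde 35. C1 is quaternary, so the acetyl group of 34 can enolise on one side only. A boron enolate leaves the methylene lactone and the C5 ester alone, and the boron ligand sets C4.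

34 to 32 to 30 (C2–C3). The acetyl group comes from carboxylic acid 32 by acyl chloride formation and cross-coupling with a methyl–zinc reagent; 32 comes from tert-butyl ester 30. C2 entered as an ester carbon in the ring-forming step. A tert-butyl ester survives the base, hydride and enolate steps in between and can be removed without a nucleophile, which matters once a lactone, a Michael acceptor and a second ester are present.

30 to 27 and 28 (O5–acyl). The ester is attached while C5–OH is the only acylable hydroxyl: C9 is silylated, C1–OH is tertiary and C4 does not yet exist. It is attached after the lactone enolate chemistry so that its α-centre is never exposed to strong base.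

27 to 23 (C11=C13). The methylene group comes from an enolate Mannich reaction and elimination on saturated lactone 23. At this stage C11 is the only enolisable carbon, because the C1 ester has no α-hydrogen and no ketone is present.

23 to 22 to 21 (C5 stereocentre). The C5 carbinol comes from ketone 22 by hydride delivered from the free C1 hydroxyl. This places the new hydroxyl trans to C1–OH, which is the target relation. 22 comes from 21 by unmasking the C1 silyl ether.

21 to 18 (O–C6). Cutting the lactone C–O bond at C6 gives keto acid 18. Forward, the ketone can enolise only toward C6; halogenation there and SN2 closure by the carboxylate from the face of the C7 arm give the cis fusion without a separate stereochemical decision. 18 derives from 17, 16 and 15 by oxidation, ester hydrolysis and silylation.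

15 to 13 (C9–O and C10–H). Anti-Markovnikov syn hydration of the trisubstituted C9=C10 alkene sets the trans C9–OH/C10–CH3 pair in one step. The face is governed by the C1 silyloxy group and the C7 arm, both α. The C5 carbonyl is co-reduced and restored later.

13 to 12 to 10 (C1–O). The tertiary hydroxyl comes from electrophilic oxygen transfer to the α-carbon of the dienolate of β-keto ester 10. This attack is deconjugative and keeps C9=C10 for the hydration.

10 to 9 to 6 and 7 (C9–C10 and C1–C5 made, C5–C9 broken). β-Keto ester 10 is the hydrolysis product of dienamine 9, which is the ring-enlarged adduct of enamine 6 and alkynoate 7. This delivers the seven-membered ring, C2 on C1, the methyl on C10, a masked C5 ketone and the C9=C10 alkene at once, with C7 already in place.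

6 to 4 and 5; 4 to 3; 3 to 1 and 2. The enamine comes from ketone 4 and pyrrolidine 5. Ketone 4 comes from malonate adduct 3 by loss of one ester, and 3 from cyclopentenone 1 and dimethyl malonate 2 by a catalytic asymmetric conjugate addition that sets C7. The malonate is trimmed before the ring enlargement for two reasons: its acidic C–H would compete as a donor toward 7, and afterwards the C2 ester is a β-keto ester that would not survive dealkoxycarbonylation.

## Alternatives that were turned down

Alternative 1: The ring bond C6–C7 and the lactone C12–O bond are cut together. An open-chain precursor ending in a C6 aldehyde and a bromomethyl acrylate unit would be treated with CrCl2 (divalent chromium). The allylchromium species adds through C7 to the aldehyde, closing the seven-membered ring, and the C6 alkoxide lactonises to the fully protected core A1.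
- For it: organochromium reagents select aldehydes over the C2 ketone, the ring and the methylene lactone appear in one late step, and A1 is only an acylation and deprotections away from the target.
- Against it: the precursor must already hold C1 (an acyclic quaternary carbinol bearing the acyl chain), C5, C9, C10 and C4 in the right relative sense, which means a long linear sequence. The closure is a medium-ring cyclisation, and the C6/C7 configuration depends on a transition state in which the neighbouring acetonide and the chain compete.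
- Comparison: on endgame economy and on C4 this route is stronger. The chosen route offers the carbocycle with C2 and the C10 methyl in four steps from bulk chemicals, no entropically disfavoured closure, and C7 from a catalytic reaction.

Alternative 2: C1–C10 and C8–C9 are cut. A 3-oxidopyrylium ylide released from a furan-derived precursor would add across an E-configured propenyl ether to give the oxygen-bridged cycloheptenone A2.
- For it: the quaternary C1 arrives with its oxygen and its carboxyl carbon, and the trans C9–O/C10–CH3 pair follows from the alkene geometry. On these two points it is stronger than the chosen route, which needs a reagent-controlled hydroxylation and a face-selective hydroboration.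
- Against it: the bridging oxygen ends on C8, a plain methylene in the target, so a reductive C–O cleavage must be added. Intermolecular additions of such ylides to simple enol ethers need a large excess of the partner and give uncertain regio- and endo/exo ratios. The absolute configuration requires an auxiliary or a resolution. The C7 arm, the C6 oxygen and the C5 configuration all remain to be installed on the enone.
- Comparison: the chosen route carries no superfluous C–O bond, fixes the absolute configuration in its first step and has the acetic acid arm on C7 from the start.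

Alternative 3: C5–C6 and C7–C8 are formed by light. A benzyloxy-substituted cyclopentenone and a dihydrofuran would be joined in a cyclobutane; hydrogenolysis of the benzyl ether then triggers retro-aldol cleavage of C5–C8 and gives the cis-fused oxolane–cycloheptanedione A3.
- For it: it is also a two-carbon ring enlargement. The cis C6–O/C7 relation and oxygen at C5 and C9 come directly, which is stronger than the chosen route, where C6 has to be oxidised later.
- Against it: in A3 C1 is a bare methylene, so the quaternary carbinol and the whole acyl chain must be built next to one of two ketones with four enolisable positions competing. C10 is formed as an epimer mixture. The head-to-head or head-to-tail sense of the photocycloaddition is not secured. The oxolane must still be oxidised to the lactone and its side arm converted into C13.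
- Comparison: the chosen route attaches C2 to C1 in the ring-forming step, so the hardest carbon is complete in skeleton when the ring appears.

Key step: step 4

Remark: tert-butyl but-2-ynoate (7), (2R)-2-methylbutanoic acid (28) and (1S)-(+)-(10-camphorsulfonyl)oxaziridine are taken as catalogue compounds.
Remark: from compound 14 on, names use the atom labels of the analysis (ring C1, C5–C10) and α/β for the ring faces; the absolute sense is fixed by the SMILES in the compound list.

## Steps

Step 1
Reactants: 1 cyclopent-2-en-1-one; 2 dimethyl malonate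
Product: 3 dimethyl 2-[(1R)-3-oxocyclopentyl]propanedioate
Conditions: NaGa[(R)-1,1'-binaphthalene-2,2'-diolate]2 (10 mol %), NaOtBu (9 mol %), THF, rt
Reagents that add atoms: none
Why: Catalytic asymmetric Michael addition; the heterobimetallic binaphtholate activates the enone as a Lewis acid and the malonate as a Brønsted base, and the (R)-ligand series should give the (R)-adduct. This centre becomes C7 and is the anchor for all later ring stereocentres.

Step 2
Reactants: 3 dimethyl 2-[(1R)-3-oxocyclopentyl]propanedioate
Product: 4 methyl 2-[(1R)-3-oxocyclopentyl]acetate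
Conditions: LiCl, H2O, DMSO, 150 °C
Reagents that add atoms: none
Why: Krapcho dealkoxycarbonylation of a geminal diester. It is placed here because a malonate C–H would compete as a donor toward the alkynoate in step 4 and because the C2 ester formed there is a β-keto ester that would be lost under the same conditions.

Step 3
Reactants: 4 methyl 2-[(1R)-3-oxocyclopentyl]acetate; 5 pyrrolidine
Product: 6 methyl 2-[(1R)-3-(pyrrolidin-1-yl)cyclopent-3-en-1-yl]acetate
Conditions: 5 (1.5 equiv), 4 Å molecular sieves, toluene, rt; filter, concentrate, use crude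
Reagents that add atoms: none
Why: Stork enamine condensation driven by removal of water. The isomer named, with the double bond toward C9 and away from the C7 arm, should predominate, and it equilibrates with the C5=C6 isomer through the iminium ion.

Step 4
Reactants: 6 methyl 2-[(1R)-3-(pyrrolidin-1-yl)cyclopent-3-en-1-yl]acetate; 7 tert-butyl but-2-ynoate
Product: 9 tert-butyl (4R)-4-(2-methoxy-2-oxoethyl)-7-methyl-2-(pyrrolidin-1-yl)cyclohepta-1,6-diene-1-carboxylate, via aminocyclobutene 8 (not isolated)
Conditions: 7 (2 equiv), toluene, 110 °C, sealed tube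
Reagents that add atoms: none
Why: The enamine carbon C9 adds in Michael fashion to the methyl-bearing alkyne carbon C10, and the resulting allenolate closes through C1 onto the iminium carbon C5 (4-exo-trig), a stepwise dipolar [2+2] addition that gives the cis-fused aminocyclobutene 8. In 8 the C5–C9 bond lies between the nitrogen lone pair on C5 and the C10=C1–ester acceptor, so it opens heterolytically in the sense of a 4π electrocyclic ring opening; the seven-membered ring thus arises by enlargement of the five-membered ring and not by an end-to-end cyclisation. The closest known reaction type is the two-carbon ring enlargement of cyclic ketone enamines with propiolates and acetylenedicarboxylates. No stereocentre is created, since C5 and C9 end as sp2 carbons, and C7 is a spectator. The step needs two selectivities: reaction through the C9 enamine, secured because the C7 arm crowds the C5=C6 isomer and its transition state while the two isomers interconvert, and the orientation of the alkyne, secured by the ester, which makes C10 the electrophilic carbon. An aprotic medium keeps the dipolar intermediate from being protonated to an open-chain adduct, and heat compensates for the lower electrophilicity of a β-methyl alkynoate.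

Step 5
Reactants: 9 tert-butyl (4R)-4-(2-methoxy-2-oxoethyl)-7-methyl-2-(pyrrolidin-1-yl)cyclohepta-1,6-diene-1-carboxylate
Product: 10 tert-butyl (5R)-5-(2-methoxy-2-oxoethyl)-2-methyl-7-oxocyclohept-2-ene-1-carboxylate
Conditions: 1 M aq HCl, THF, rt
Reagents that add atoms: water, O
Why: Acid hydrolysis of a vinylogous carbamate: protonation at C1, addition of water to the iminium carbon C5 and loss of pyrrolidine. The C9=C10 alkene is untouched; 10 is expected mainly as its hydrogen-bonded enol and is used at once to avoid migration of the alkene into conjugation.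

Step 6
Reactants: 10 tert-butyl (5R)-5-(2-methoxy-2-oxoethyl)-2-methyl-7-oxocyclohept-2-ene-1-carboxylate
Product: 12 tert-butyl (1S,5R)-1-hydroxy-5-(2-methoxy-2-oxoethyl)-2-methyl-7-oxocyclohept-2-ene-1-carboxylate, via sodium dienolate 11 (not isolated)
Conditions: NaN(SiMe3)2 (1.05 equiv), THF, −78 °C; (1S)-(+)-(10-camphorsulfonyl)oxaziridine (1.2 equiv), −78 to −40 °C; NH4Cl
Reagents that add atoms: (1S)-(+)-(10-camphorsulfonyl)oxaziridine, CC1(C)[C@@H]2CC[C@]13CS(=O)(=O)N4O[C@@]34C2
Why: Davis hydroxylation of a β-keto ester enolate; the dienolate reacts at its α-carbon C1 (deconjugative attack), which creates the tertiary alcohol and keeps C9=C10. C7 is too remote to bias the planar dienolate, so the face is chosen by the chiral oxaziridine; the (+)-reagent is named for delivery to the α face (1S), and its enantiomer is the direct recourse if the sense is the opposite one.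

Step 7
Reactants: 12 tert-butyl (1S,5R)-1-hydroxy-5-(2-methoxy-2-oxoethyl)-2-methyl-7-oxocyclohept-2-ene-1-carboxylate
Product: 13 tert-butyl (1S,5R)-5-(2-methoxy-2-oxoethyl)-2-methyl-7-oxo-1-(triethylsilyloxy)cyclohept-2-ene-1-carboxylate
Conditions: Et3SiOTf, 2,6-lutidine, CH2Cl2, −78 °C
Reagents that add atoms: triethylsilyl trifluoromethanesulfonate, CC[Si](CC)(CC)OS(=O)(=O)C(F)(F)F
Why: Silylation of a tertiary alcohol with a silyl triflate and a hindered base, fast enough at −78 °C to spare the tert-butyl ester. The silyl ether shields the α face at C1 for step 8 and suppresses ketol rearrangement.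

Step 8
Reactants: 13 tert-butyl (1S,5R)-5-(2-methoxy-2-oxoethyl)-2-methyl-7-oxo-1-(triethylsilyloxy)cyclohept-2-ene-1-carboxylate
Product: 15 tert-butyl 5ξ,9β-dihydroxy-7α-(2-methoxy-2-oxoethyl)-10α-methyl-1α-(triethylsilyloxy)cycloheptane-1β-carboxylate (both C5 epimers), via alkylborane 14 (not isolated)
Conditions: BH3·THF (3 equiv), THF, 0 °C to rt; then 30 % H2O2, 3 M aq NaOAc, 0 °C
Reagents that add atoms: hydrogen peroxide, OO
Why: Brown hydroboration–oxidation; boron goes to the less substituted C9 and hydrogen to C10 in a syn addition from the β face, anti to the C1 silyloxy group and to the C7 arm, so that after oxidation with retention C9–OH is β and the C10 methyl α. The C5 ketone is reduced at the same time, which is accepted because C5 is re-oxidised in step 11.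

Step 9
Reactants: 15 tert-butyl 5ξ,9β-dihydroxy-7α-(2-methoxy-2-oxoethyl)-10α-methyl-1α-(triethylsilyloxy)cycloheptane-1β-carboxylate
Product: 16 tert-butyl 9β-(tert-butyldimethylsilyloxy)-5ξ-hydroxy-7α-(2-methoxy-2-oxoethyl)-10α-methyl-1α-(triethylsilyloxy)cycloheptane-1β-carboxylate
Conditions: tBuMe2SiCl (1.1 equiv), imidazole, DMF, 0 °C to rt
Reagents that add atoms: tert-butyldimethylsilyl chloride, CC(C)(C)[Si](C)(C)Cl
Why: Site-selective silylation; the C9 hydroxyl lies between a CH2 and a CH group and is far less hindered than the C5 hydroxyl next to the quaternary C1, so one equivalent of silyl chloride should protect C9 only.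

Step 10
Reactants: 16 tert-butyl 9β-(tert-butyldimethylsilyloxy)-5ξ-hydroxy-7α-(2-methoxy-2-oxoethyl)-10α-methyl-1α-(triethylsilyloxy)cycloheptane-1β-carboxylate
Product: 17 [1β-(tert-butoxycarbonyl)-9β-(tert-butyldimethylsilyloxy)-5ξ-hydroxy-10α-methyl-1α-(triethylsilyloxy)cycloheptan-7α-yl]acetic acid
Conditions: LiOH (2 equiv), THF/H2O 3:1, 0 °C; then 1 M HCl to pH 4
Reagents that add atoms: lithium hydroxide, [Li+].[OH-]
Why: Saponification of the unhindered methyl ester; the tert-butyl ester on the quaternary C1 and both silyl ethers are inert at 0 °C. It is run before the C5 ketone is restored so that hydroxide cannot start a retro-Claisen cleavage of a β-keto ester.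

Step 11
Reactants: 17 [1β-(tert-butoxycarbonyl)-9β-(tert-butyldimethylsilyloxy)-5ξ-hydroxy-10α-methyl-1α-(triethylsilyloxy)cycloheptan-7α-yl]acetic acid
Product: 18 [1β-(tert-butoxycarbonyl)-9β-(tert-butyldimethylsilyloxy)-10α-methyl-5-oxo-1α-(triethylsilyloxy)cycloheptan-7α-yl]acetic acid
Conditions: Dess–Martin periodinane, NaHCO3, CH2Cl2, rt
Reagents that add atoms: none
Why: Dess–Martin oxidation of the hindered secondary C5 alcohol; both C5 epimers converge on one ketone, and the free acid and silyl ethers are tolerated.

Step 12
Reactants: 18 [1β-(tert-butoxycarbonyl)-9β-(tert-butyldimethylsilyloxy)-10α-methyl-5-oxo-1α-(triethylsilyloxy)cycloheptan-7α-yl]acetic acid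
Product: 21 [1β-(tert-butoxycarbonyl)-9β-(tert-butyldimethylsilyloxy)-6α-hydroxy-10α-methyl-5-oxo-1α-(triethylsilyloxy)cycloheptan-7α-yl]acetic acid γ-lactone, via dilithium enolate carboxylate 19 (not isolated), via 6β-iodo ketone carboxylate 20 (not isolated)
Conditions: LiN(SiMe3)2 (2.2 equiv), THF, −78 °C; I2 (1.1 equiv), −78 to 0 °C
Reagents that add atoms: none
Why: Enolate iodination followed by intramolecular carboxylate displacement (oxidative lactonisation); the ketone can enolise only toward C6 because C1 is quaternary. Iodine enters anti to the C7 arm (6β), and the carboxylate then displaces iodide from the α face in a 5-exo-tet SN2 step with inversion, which can only give the cis-fused lactone with C6–O α; any 6α-iodide equilibrates by iodide exchange and is drained the same way.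

Step 13
Reactants: 21 [1β-(tert-butoxycarbonyl)-9β-(tert-butyldimethylsilyloxy)-6α-hydroxy-10α-methyl-5-oxo-1α-(triethylsilyloxy)cycloheptan-7α-yl]acetic acid γ-lactone
Product: 22 [1β-(tert-butoxycarbonyl)-9β-(tert-butyldimethylsilyloxy)-1α,6α-dihydroxy-10α-methyl-5-oxocycloheptan-7α-yl]acetic acid 6-γ-lactone
Conditions: HF·pyridine, pyridine, THF, 0 °C
Reagents that add atoms: none
Why: Selective fluoride cleavage of the triethylsilyl ether beside the secondary tert-butyldimethylsilyl ether, following the usual order of lability; it frees the C1 hydroxyl that must direct step 14.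

Step 14
Reactants: 22 [1β-(tert-butoxycarbonyl)-9β-(tert-butyldimethylsilyloxy)-1α,6α-dihydroxy-10α-methyl-5-oxocycloheptan-7α-yl]acetic acid 6-γ-lactone
Product: 23 [1β-(tert-butoxycarbonyl)-9β-(tert-butyldimethylsilyloxy)-1α,5β,6α-trihydroxy-10α-methylcycloheptan-7α-yl]acetic acid 6-γ-lactone
Conditions: Me4NBH(OAc)3 (5 equiv), MeCN/AcOH 1:1, −30 to 0 °C
Reagents that add atoms: none
Why: Hydroxyl-directed reduction of the Evans–Saksena type; the C1 hydroxyl exchanges onto boron and the hydride is delivered intramolecularly to the α face of the C5 carbonyl, so the new hydroxyl is β, trans to C1–OH and to C6–O. Triacetoxyborohydride does not reduce ketones or lactones without such delivery.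

Step 15
Reactants: 23 [1β-(tert-butoxycarbonyl)-9β-(tert-butyldimethylsilyloxy)-1α,5β,6α-trihydroxy-10α-methylcycloheptan-7α-yl]acetic acid 6-γ-lactone
Product: 27 2-[1β-(tert-butoxycarbonyl)-9β-(tert-butyldimethylsilyloxy)-1α,5β,6α-trihydroxy-10α-methylcycloheptan-7α-yl]prop-2-enoic acid 6-γ-lactone, via trilithium alkoxide enolate 24 (not isolated), via Mannich base 25 (not isolated), via methiodide 26 (not isolated)
Conditions: LiN(iPr)2 (3.3 equiv), THF, −78 °C; [Me2N=CH2]I (2 equiv), −78 to 0 °C; aqueous work-up; MeI, MeOH, rt; aq NaHCO3, CH2Cl2, rt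
Reagents that add atoms: N,N-dimethylmethyleneiminium iodide (Eschenmoser's salt), C=[N+](C)C.[I-]
Why: α-Methylenation of a lactone through its enolate, Mannich reaction with Eschenmoser's salt and Hofmann-type elimination of the quaternised amine. C11 is the only enolisable carbon, since the tert-butyl ester has no α-hydrogen and the two hydroxyls ride as lithium alkoxides, and the elimination can only give the exocyclic alkene.

Step 16
Reactants: 27 2-[1β-(tert-butoxycarbonyl)-9β-(tert-butyldimethylsilyloxy)-1α,5β,6α-trihydroxy-10α-methylcycloheptan-7α-yl]prop-2-enoic acid 6-γ-lactone; 28 (2R)-2-methylbutanoic acid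
Product: 30 2-[1β-(tert-butoxycarbonyl)-9β-(tert-butyldimethylsilyloxy)-1α,6α-dihydroxy-10α-methyl-5β-[(2R)-2-methylbutanoyloxy]cycloheptan-7α-yl]prop-2-enoic acid 6-γ-lactone, via mixed anhydride 29 (not isolated)
Conditions: 28 (3 equiv), 2,4,6-trichlorobenzoyl chloride, Et3N, THF, rt; then 27, DMAP, toluene, 40 °C
Reagents that add atoms: none
Why: Yamaguchi esterification of the hindered secondary C5 hydroxyl; the tertiary C1 hydroxyl does not react, and mixed-anhydride activation keeps the α-centre of the acid from epimerising.

Step 17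
Reactants: 30 2-[1β-(tert-butoxycarbonyl)-9β-(tert-butyldimethylsilyloxy)-1α,6α-dihydroxy-10α-methyl-5β-[(2R)-2-methylbutanoyloxy]cycloheptan-7α-yl]prop-2-enoic acid 6-γ-lactone
Product: 32 9β-(tert-butyldimethylsilyloxy)-7α-(1-carboxyethenyl)-6α-hydroxy-10α-methyl-5β-[(2R)-2-methylbutanoyloxy]-1α-(triethylsilyloxy)cycloheptane-1β-carboxylic acid 12,6-lactone, via triethylsilyl ester 31 (not isolated)
Conditions: Et3SiOTf (3.5 equiv), 2,6-lutidine (5 equiv), CH2Cl2, 0 °C to rt; then pH 7 buffer, THF
Reagents that add atoms: triethylsilyl trifluoromethanesulfonate, CC[Si](CC)(CC)OS(=O)(=O)C(F)(F)F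
Why: Silyl triflate cleavage of a tert-butyl ester (loss of 2-methylpropene from the O-silylated ester) with concurrent silylation of the C1 hydroxyl. Aqueous work-up hydrolyses only the silyl ester, so the C2 acid is freed without any nucleophile that would attack the lactone, the methylene group or the C5 ester.

Step 18
Reactants: 32 9β-(tert-butyldimethylsilyloxy)-7α-(1-carboxyethenyl)-6α-hydroxy-10α-methyl-5β-[(2R)-2-methylbutanoyloxy]-1α-(triethylsilyloxy)cycloheptane-1β-carboxylic acid 12,6-lactone
Product: 34 2-[1β-acetyl-9β-(tert-butyldimethylsilyloxy)-6α-hydroxy-10α-methyl-5β-[(2R)-2-methylbutanoyloxy]-1α-(triethylsilyloxy)cycloheptan-7α-yl]prop-2-enoic acid γ-lactone, via acid chloride 33 (not isolated)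
Conditions: 1-chloro-N,N,2-trimethylprop-1-en-1-amine, CH2Cl2, 0 °C to rt; then Me2Zn (1.5 equiv), Pd(PPh3)4 (5 mol %), THF, 0 °C
Reagents that add atoms: dimethylzinc, C[Zn]C
Why: Neutral acid chloride formation with an α-chloroenamine, then Negishi-type acylation: zerovalent palladium inserts into the C–Cl bond and dimethylzinc transfers one methyl group. Organozinc reagents do not add to the methylene lactone, the esters or the product ketone.

Step 19
Reactants: 34 2-[1β-acetyl-9β-(tert-butyldimethylsilyloxy)-6α-hydroxy-10α-methyl-5β-[(2R)-2-methylbutanoyloxy]-1α-(triethylsilyloxy)cycloheptan-7α-yl]prop-2-enoic acid γ-lactone; 35 acetaldehyde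
Product: 38 2-[9β-(tert-butyldimethylsilyloxy)-6α-hydroxy-1β-[(3S)-3-hydroxybutanoyl]-10α-methyl-5β-[(2R)-2-methylbutanoyloxy]-1α-(triethylsilyloxy)cycloheptan-7α-yl]prop-2-enoic acid γ-lactone, via enol borinate 36 (not isolated), via boron aldolate 37 (not isolated)
Conditions: Ipc2BCl (1.5 equiv, one enantiomer), Et3N, Et2O, −78 to 0 °C; 35 (5 equiv), −78 to −20 °C; pH 7 buffer, MeOH, 30 % H2O2, 0 °C
Reagents that add atoms: none
Why: Paterson boron aldol reaction; the ketone enolises only toward its methyl group, and the enol diisopinocampheylborinate adds to acetaldehyde under reagent control. The reagent enantiomer is chosen for addition to the re face, which gives (4S); the weak base and low temperature leave the methylene lactone and both esters untouched.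

Step 20
Reactants: 38 2-[9β-(tert-butyldimethylsilyloxy)-6α-hydroxy-1β-[(3S)-3-hydroxybutanoyl]-10α-methyl-5β-[(2R)-2-methylbutanoyloxy]-1α-(triethylsilyloxy)cycloheptan-7α-yl]prop-2-enoic acid γ-lactone
Product: 39 2-[1α,6α,9β-trihydroxy-1β-[(3S)-3-hydroxybutanoyl]-10α-methyl-5β-[(2R)-2-methylbutanoyloxy]cycloheptan-7α-yl]prop-2-enoic acid 6-γ-lactone (target)
Conditions: HF·pyridine, THF, 0 °C to rt
Reagents that add atoms: none
Why: Fluoride-mediated cleavage of both silyl ethers under buffered, mildly acidic conditions that the β-hydroxy ketone, the ketol and the methylene lactone should tolerate; no stereocentre is affected.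

## Compound list

1 | cyclopent-2-en-1-one | O=C1C=CCC1 | starting material
2 | dimethyl malonate | COC(=O)CC(=O)OC | starting material
3 | dimethyl 2-[(1R)-3-oxocyclopentyl]propanedioate | COC(=O)C(C(=O)OC)[C@@H]1CCC(=O)C1 | intermediate
4 | methyl 2-[(1R)-3-oxocyclopentyl]acetate | COC(=O)C[C@@H]1CCC(=O)C1 | intermediate
5 | pyrrolidine | C1CCNC1 | starting material
6 | methyl 2-[(1R)-3-(pyrrolidin-1-yl)cyclopent-3-en-1-yl]acetate | COC(=O)C[C@@H]1CC=C(N2CCCC2)C1 | intermediate
7 | tert-butyl but-2-ynoate | CC#CC(=O)OC(C)(C)C | starting material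
8 | tert-butyl (3R)-3-(2-methoxy-2-oxoethyl)-7-methyl-5-(pyrrolidin-1-yl)bicyclo[3.2.0]hept-6-ene-6-carboxylate (cis ring fusion, both fusion diastereomers) | COC(=O)C[C@@H]1CC2C(C)=C(C(=O)OC(C)(C)C)C2(N3CCCC3)C1 | intermediate (not isolated)
9 | tert-butyl (4R)-4-(2-methoxy-2-oxoethyl)-7-methyl-2-(pyrrolidin-1-yl)cyclohepta-1,6-diene-1-carboxylate | CC(C)(C)OC(=O)C1=C(N2CCCC2)C[C@H](CC(=O)OC)CC=C1C | intermediate
10 | tert-butyl (5R)-5-(2-methoxy-2-oxoethyl)-2-methyl-7-oxocyclohept-2-ene-1-carboxylate (C1 epimers and enol form) | COC(=O)C[C@@H]1CC=C(C)C(C(=O)OC(C)(C)C)C(=O)C1 | intermediate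
11 | sodium dienolate of 10 | [Na+].COC(=O)C[C@@H]1CC=C(C)C(C(=O)OC(C)(C)C)=C([O-])C1 | intermediate (not isolated)
12 | tert-butyl (1S,5R)-1-hydroxy-5-(2-methoxy-2-oxoethyl)-2-methyl-7-oxocyclohept-2-ene-1-carboxylate | COC(=O)C[C@@H]1CC=C(C)[C@@](O)(C(=O)OC(C)(C)C)C(=O)C1 | intermediate
13 | tert-butyl (1S,5R)-5-(2-methoxy-2-oxoethyl)-2-methyl-7-oxo-1-(triethylsilyloxy)cyclohept-2-ene-1-carboxylate | COC(=O)C[C@@H]1CC=C(C)[C@@](O[Si](CC)(CC)CC)(C(=O)OC(C)(C)C)C(=O)C1 | intermediate
14 | alkylborane from 13 (C9β-boranyl, C5-O-boranyl, H on C10β; drawn as the monomer) | COC(=O)C[C@@H]1C[C@@H]([BH2])[C@H](C)[C@@](O[Si](CC)(CC)CC)(C(=O)OC(C)(C)C)C(O[BH2])C1 | intermediate (not isolated)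
15 | tert-butyl 5ξ,9β-dihydroxy-7α-(2-methoxy-2-oxoethyl)-10α-methyl-1α-(triethylsilyloxy)cycloheptane-1β-carboxylate (both C5 epimers) | COC(=O)C[C@@H]1C[C@@H](O)[C@H](C)[C@@](O[Si](CC)(CC)CC)(C(=O)OC(C)(C)C)C(O)C1 | intermediate
16 | tert-butyl 9β-(tert-butyldimethylsilyloxy)-5ξ-hydroxy-7α-(2-methoxy-2-oxoethyl)-10α-methyl-1α-(triethylsilyloxy)cycloheptane-1β-carboxylate | COC(=O)C[C@@H]1C[C@@H](O[Si](C)(C)C(C)(C)C)[C@H](C)[C@@](O[Si](CC)(CC)CC)(C(=O)OC(C)(C)C)C(O)C1 | intermediate
17 | [1β-(tert-butoxycarbonyl)-9β-(tert-butyldimethylsilyloxy)-5ξ-hydroxy-10α-methyl-1α-(triethylsilyloxy)cycloheptan-7α-yl]acetic acid | OC(=O)C[C@@H]1C[C@@H](O[Si](C)(C)C(C)(C)C)[C@H](C)[C@@](O[Si](CC)(CC)CC)(C(=O)OC(C)(C)C)C(O)C1 | intermediate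
18 | [1β-(tert-butoxycarbonyl)-9β-(tert-butyldimethylsilyloxy)-10α-methyl-5-oxo-1α-(triethylsilyloxy)cycloheptan-7α-yl]acetic acid | OC(=O)C[C@@H]1C[C@@H](O[Si](C)(C)C(C)(C)C)[C@H](C)[C@@](O[Si](CC)(CC)CC)(C(=O)OC(C)(C)C)C(=O)C1 | intermediate
19 | dilithium salt of 18 (carboxylate and C5=C6 enolate) | [Li+].[Li+].[O-]C(=O)C[C@@H]1C[C@@H](O[Si](C)(C)C(C)(C)C)[C@H](C)[C@@](O[Si](CC)(CC)CC)(C(=O)OC(C)(C)C)C([O-])=C1 | intermediate (not isolated)
20 | lithium [1β-(tert-butoxycarbonyl)-9β-(tert-butyldimethylsilyloxy)-6β-iodo-10α-methyl-5-oxo-1α-(triethylsilyloxy)cycloheptan-7α-yl]acetate | [Li+].[O-]C(=O)C[C@@H]1C[C@@H](O[Si](C)(C)C(C)(C)C)[C@H](C)[C@@](O[Si](CC)(CC)CC)(C(=O)OC(C)(C)C)C(=O)[C@H]1I | intermediate (not isolated)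
21 | [1β-(tert-butoxycarbonyl)-9β-(tert-butyldimethylsilyloxy)-6α-hydroxy-10α-methyl-5-oxo-1α-(triethylsilyloxy)cycloheptan-7α-yl]acetic acid γ-lactone | C1C(=O)O[C@@H]2[C@H]1C[C@@H](O[Si](C)(C)C(C)(C)C)[C@H](C)[C@@](O[Si](CC)(CC)CC)(C(=O)OC(C)(C)C)C2=O | intermediate
22 | [1β-(tert-butoxycarbonyl)-9β-(tert-butyldimethylsilyloxy)-1α,6α-dihydroxy-10α-methyl-5-oxocycloheptan-7α-yl]acetic acid 6-γ-lactone | C1C(=O)O[C@@H]2[C@H]1C[C@@H](O[Si](C)(C)C(C)(C)C)[C@H](C)[C@@](O)(C(=O)OC(C)(C)C)C2=O | intermediate
23 | [1β-(tert-butoxycarbonyl)-9β-(tert-butyldimethylsilyloxy)-1α,5β,6α-trihydroxy-10α-methylcycloheptan-7α-yl]acetic acid 6-γ-lactone | C1C(=O)O[C@@H]2[C@H]1C[C@@H](O[Si](C)(C)C(C)(C)C)[C@H](C)[C@@](O)(C(=O)OC(C)(C)C)[C@H]2O | intermediate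
24 | trilithium salt of 23 (O1 and O5 alkoxides, lactone enolate) | [Li+].[Li+].[Li+].C1=C([O-])O[C@@H]2[C@H]1C[C@@H](O[Si](C)(C)C(C)(C)C)[C@H](C)[C@@]([O-])(C(=O)OC(C)(C)C)[C@H]2[O-] | intermediate (not isolated)
25 | 11-(dimethylaminomethyl) derivative of 23 (Mannich base, C11 epimers) | CN(C)CC1C(=O)O[C@@H]2[C@H]1C[C@@H](O[Si](C)(C)C(C)(C)C)[C@H](C)[C@@](O)(C(=O)OC(C)(C)C)[C@H]2O | intermediate (not isolated)
26 | trimethylammonium iodide from 25 | C[N+](C)(C)CC1C(=O)O[C@@H]2[C@H]1C[C@@H](O[Si](C)(C)C(C)(C)C)[C@H](C)[C@@](O)(C(=O)OC(C)(C)C)[C@H]2O.[I-] | intermediate (not isolated)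
27 | 2-[1β-(tert-butoxycarbonyl)-9β-(tert-butyldimethylsilyloxy)-1α,5β,6α-trihydroxy-10α-methylcycloheptan-7α-yl]prop-2-enoic acid 6-γ-lactone | C=C1C(=O)O[C@@H]2[C@H]1C[C@@H](O[Si](C)(C)C(C)(C)C)[C@H](C)[C@@](O)(C(=O)OC(C)(C)C)[C@H]2O | intermediate
28 | (2R)-2-methylbutanoic acid | CC[C@@H](C)C(=O)O | starting material
29 | (2R)-2-methylbutanoic 2,4,6-trichlorobenzoic anhydride | CC[C@@H](C)C(=O)OC(=O)c1c(Cl)cc(Cl)cc1Cl | intermediate (not isolated)
30 | 2-[1β-(tert-butoxycarbonyl)-9β-(tert-butyldimethylsilyloxy)-1α,6α-dihydroxy-10α-methyl-5β-[(2R)-2-methylbutanoyloxy]cycloheptan-7α-yl]prop-2-enoic acid 6-γ-lactone | C=C1C(=O)O[C@@H]2[C@H]1C[C@@H](O[Si](C)(C)C(C)(C)C)[C@H](C)[C@@](O)(C(=O)OC(C)(C)C)[C@H]2OC(=O)[C@H](C)CC | intermediate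
31 | triethylsilyl ester of 32 | C=C1C(=O)O[C@@H]2[C@H]1C[C@@H](O[Si](C)(C)C(C)(C)C)[C@H](C)[C@@](O[Si](CC)(CC)CC)(C(=O)O[Si](CC)(CC)CC)[C@H]2OC(=O)[C@H](C)CC | intermediate (not isolated)
32 | 9β-(tert-butyldimethylsilyloxy)-7α-(1-carboxyethenyl)-6α-hydroxy-10α-methyl-5β-[(2R)-2-methylbutanoyloxy]-1α-(triethylsilyloxy)cycloheptane-1β-carboxylic acid 12,6-lactone | C=C1C(=O)O[C@@H]2[C@H]1C[C@@H](O[Si](C)(C)C(C)(C)C)[C@H](C)[C@@](O[Si](CC)(CC)CC)(C(=O)O)[C@H]2OC(=O)[C@H](C)CC | intermediate
33 | acid chloride of 32 (C2 carbonyl chloride) | C=C1C(=O)O[C@@H]2[C@H]1C[C@@H](O[Si](C)(C)C(C)(C)C)[C@H](C)[C@@](O[Si](CC)(CC)CC)(C(=O)Cl)[C@H]2OC(=O)[C@H](C)CC | intermediate (not isolated)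
34 | 2-[1β-acetyl-9β-(tert-butyldimethylsilyloxy)-6α-hydroxy-10α-methyl-5β-[(2R)-2-methylbutanoyloxy]-1α-(triethylsilyloxy)cycloheptan-7α-yl]prop-2-enoic acid γ-lactone | C=C1C(=O)O[C@@H]2[C@H]1C[C@@H](O[Si](C)(C)C(C)(C)C)[C@H](C)[C@@](O[Si](CC)(CC)CC)(C(C)=O)[C@H]2OC(=O)[C@H](C)CC | intermediate
35 | acetaldehyde | CC=O | starting material
36 | enol diisopinocampheylborinate of 34 (Ipc stereocentres left unspecified in the SMILES of 36 and 37) | C=C1C(=O)O[C@@H]2[C@H]1C[C@@H](O[Si](C)(C)C(C)(C)C)[C@H](C)[C@@](O[Si](CC)(CC)CC)(C(=C)OB(C3CC4CC(C3C)C4(C)C)C3CC4CC(C3C)C4(C)C)[C@H]2OC(=O)[C@H](C)CC | intermediate (not isolated)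
37 | O4-diisopinocampheylboryl ether of 38 (boron aldolate) | C=C1C(=O)O[C@@H]2[C@H]1C[C@@H](O[Si](C)(C)C(C)(C)C)[C@H](C)[C@@](O[Si](CC)(CC)CC)(C(=O)C[C@H](C)OB(C3CC4CC(C3C)C4(C)C)C3CC4CC(C3C)C4(C)C)[C@H]2OC(=O)[C@H](C)CC | intermediate (not isolated)
38 | 2-[9β-(tert-butyldimethylsilyloxy)-6α-hydroxy-1β-[(3S)-3-hydroxybutanoyl]-10α-methyl-5β-[(2R)-2-methylbutanoyloxy]-1α-(triethylsilyloxy)cycloheptan-7α-yl]prop-2-enoic acid γ-lactone | C=C1C(=O)O[C@@H]2[C@H]1C[C@@H](O[Si](C)(C)C(C)(C)C)[C@H](C)[C@@](O[Si](CC)(CC)CC)(C(=O)C[C@H](C)O)[C@H]2OC(=O)[C@H](C)CC | intermediate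
39 | 2-[1α,6α,9β-trihydroxy-1β-[(3S)-3-hydroxybutanoyl]-10α-methyl-5β-[(2R)-2-methylbutanoyloxy]cycloheptan-7α-yl]prop-2-enoic acid 6-γ-lactone (1S,4S,5S,6R,7S,9R,10S) | C=C1C(=O)O[C@@H]2[C@H]1C[C@@H](O)[C@H](C)[C@@](O)(C(=O)C[C@H](C)O)[C@H]2OC(=O)[C@H](C)CC | target

## Step count and least certain steps

Total: 20 steps. Longest linear sequence: 20 steps (1 and 2 to 39); 5, 7, 28 and 35 enter as bought components.

Step 4 (key step).
- What may go wrong: conjugate addition of the enamine to a β-methyl alkynoate is slow, so proton transfer within the dipolar intermediate to an open-chain dienamine, reaction through the C5=C6 enamine isomer and thermal loss of the enamine can all compete.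
- Fallback, from 4 back to 10: the acceptor is activated by acid and the donor becomes a silyl enol ether. Ketone 4 is silylated (tBuMe2SiOTf, Et3N) to methyl 2-[(1R)-3-(tert-butyldimethylsilyloxy)cyclopent-3-en-1-yl]acetate F1. A Tf2NH-catalysed [2+2] addition with 7 (CH2Cl2, −78 °C) gives tert-butyl (3R)-5-(tert-butyldimethylsilyloxy)-3-(2-methoxy-2-oxoethyl)-7-methylbicyclo[3.2.0]hept-6-ene-6-carboxylate F2. Heating in toluene opens F2 to tert-butyl (4R)-2-(tert-butyldimethylsilyloxy)-4-(2-methoxy-2-oxoethyl)-7-methylcyclohepta-1,6-diene-1-carboxylate F3, and HF·pyridine converts F3 into 10. The same two bonds are formed and the same bond is broken.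

Step 6.
- What may go wrong: poor facial selectivity at C1, because the substrate itself does not differentiate the faces of the dienolate and the chiral oxidant may discriminate only weakly; some attack at C9 is also possible.
- Fallback, from 10 to 12 directly: the control element is moved from the oxidant to a catalyst. The β-keto ester is bound as a bidentate enolate to Cu(OTf)2 (divalent copper) carrying a C2-symmetric bis(oxazoline) ligand and is hydroxylated with achiral 3-phenyl-2-(phenylsulfonyl)oxaziridine. tert-Butyl β-keto esters are the favoured substrates of such chelate-controlled hydroxylations. No new compound is involved.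

Step 8.
- What may go wrong: addition from the α face, syn to the silyloxy group, because the tert-butoxycarbonyl group on the β face of C1 is itself bulky; this would give the wrong C9/C10 pair. Slow reduction of the methyl ester by excess borane is a lesser risk.
- Fallback, from 13 to 15: the face is taken out of the hands of the substrate by hydroborating with monoisopinocampheylborane (from (−)-α-pinene, or its enantiomer if the other face is matched), followed by the same oxidation. The reagent also reduces C5, so 15 is reached directly. No new compound is involved.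

Step 19.
- What may go wrong: low diastereoselectivity at C4, since methyl ketone boron aldol reactions with a small aldehyde are only moderately selective and the chiral ketone may be mismatched with the ligand; retro-aldol on work-up is a lesser risk.
- Fallback, from 34 to 38: the aldehyde face is set by a chiral Lewis acid instead of by the enolate. Ketone 34 is converted (Me3SiOTf, Et3N, −78 °C) into its trimethylsilyl enol ether F4. A Mukaiyama aldol reaction with 35, catalysed by the enantiomer of 2-butyl-4-(1H-indol-3-ylmethyl)-3-(4-methylphenylsulfonyl)-1,3,2-oxazaborolidin-5-one that shields the si face of the aldehyde, gives the O4-trimethylsilyl ether F5, which dilute acid converts into 38.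

## Further compounds

F1 | step 4 | methyl 2-[(1R)-3-(tert-butyldimethylsilyloxy)cyclopent-3-en-1-yl]acetate | COC(=O)C[C@@H]1CC=C(O[Si](C)(C)C(C)(C)C)C1
F2 | step 4 | tert-butyl (3R)-5-(tert-butyldimethylsilyloxy)-3-(2-methoxy-2-oxoethyl)-7-methylbicyclo[3.2.0]hept-6-ene-6-carboxylate | COC(=O)C[C@@H]1CC2C(C)=C(C(=O)OC(C)(C)C)C2(O[Si](C)(C)C(C)(C)C)C1
F3 | step 4 | tert-butyl (4R)-2-(tert-butyldimethylsilyloxy)-4-(2-methoxy-2-oxoethyl)-7-methylcyclohepta-1,6-diene-1-carboxylate | CC(C)(C)OC(=O)C1=C(O[Si](C)(C)C(C)(C)C)C[C@H](CC(=O)OC)CC=C1C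
F0 | step 6 | none | none
F0 | step 8 | none | none
F4 | step 19 | trimethylsilyl enol ether of 34 | C=C1C(=O)O[C@@H]2[C@H]1C[C@@H](O[Si](C)(C)C(C)(C)C)[C@H](C)[C@@](O[Si](CC)(CC)CC)(C(=C)O[Si](C)(C)C)[C@H]2OC(=O)[C@H](C)CC
F5 | step 19 | O4-trimethylsilyl ether of 38 | C=C1C(=O)O[C@@H]2[C@H]1C[C@@H](O[Si](C)(C)C(C)(C)C)[C@H](C)[C@@](O[Si](CC)(CC)CC)(C(=O)C[C@H](C)O[Si](C)(C)C)[C@H]2OC(=O)[C@H](C)CC
A1 | alternative 1 | protected target core with the methylene lactone, an acetonide across O1 and O5 and silyl ethers on O9 and O4 | C=C1C(=O)O[C@@H]2[C@H]1C[C@@H](O[Si](C)(C)C(C)(C)C)[C@H](C)[C@]3(C(=O)C[C@H](C)O[Si](C)(C)C(C)(C)C)OC(C)(C)O[C@@H]23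
A2 | alternative 2 | ethyl 6-benzyloxy-7-methyl-2-oxo-8-oxabicyclo[3.2.1]oct-3-ene-1-carboxylate | CCOC(=O)[C@@]12O[C@@H](C=CC1=O)[C@@H](OCc1ccccc1)[C@@H]2C
A3 | alternative 3 | cis-fused oxolane–cycloheptane-1,4-dione with a silyloxymethyl arm (C10 epimers) | CC(C)(C)[Si](c1ccccc1)(c1ccccc1)OC[C@@H]1CO[C@@H]2[C@H]1CC(=O)C(C)CC2=O
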